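**Retrosynthetic overview**
The target is a (4→6)-linked dimer: a (2S)-2,4-trans-4-arylflavan (upper unit) on C6 of an all-cis (2R,3R,4R)-flavan-3,4-diol (lower unit). The last C–C disconnection is the interflavan bond, a Friedel–Crafts union of an upper flavan-4-ol with the diol-protected lower unit, followed by global hydrogenolysis.
The lower pyran ring C is opened at C4–C4a. An acyclic aryl ether hydroxy ester is closed in one pot by ester semi-reduction and chelation-controlled intramolecular hydroxyalkylation, which forms the C4–C4a bond, ring C and the C4 carbinol centre together.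
Enabling feature: in lower ring A, C4a is the only free carbon ortho to the ether oxygen O1 (C8 carries oxygen) and is para to the C7 oxygen, so the arene is nucleophilic exactly where the O1–C2–C3 tether can reach. The C3 hydroxyl next to the C4 carbonyl closes a five-membered chelate that fixes the 3,4-cis diol.
The acyclic ester comes from SN2 opening of a cis-glycidate (Still–Gennari, then Jacobsen epoxidation) by 2,3-bis(benzyloxy)phenol. The upper unit comes from asymmetric conjugate addition of an arylboronic acid to a chromone.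
Ring order: lower ring C (step 6); upper pyranone ring (step 9, made separately); union of the two units (step 12).

Key step: step 6

Remark: flavan numbering is used for both units (O1, C2, C3, C4, C4a, C5–C8, C8a; B-ring atoms primed). The upper unit is the 4-arylflavan and the lower unit the flavan-3,4-diol. A CIP descriptor can change between protected and free compounds without any change in geometry.

**Route**

Step 1
Reactants: 1 4-(benzyloxy)benzaldehyde
Product: 2 methyl (2Z)-3-[4-(benzyloxy)phenyl]prop-2-enoate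
Conditions: (CF3CH2O)2P(O)CH2CO2Me, KN(SiMe3)2, 18-crown-6, THF, −78 °C
Reagents that add atoms: methyl bis(2,2,2-trifluoroethyl)phosphonoacetate, COC(=O)CP(=O)(OCC(F)(F)F)OCC(F)(F)F
Why: Still–Gennari olefination: the electron-poor bis(trifluoroethyl) phosphonate with a dissociated potassium counter-ion eliminates fast and irreversibly from the kinetic adduct, which should give the Z-enoate needed for a cis-epoxide (no stereocenter is formed).

Step 2
Reactants: 2 methyl (2Z)-3-[4-(benzyloxy)phenyl]prop-2-enoate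
Product: 3 methyl (2S,3S)-3-[4-(benzyloxy)phenyl]oxirane-2-carboxylate (cis-epoxide)
Conditions: (S,S)-Mn(salen)Cl (5 mol%; salen = N,N'-bis(3,5-di-tert-butylsalicylidene)cyclohexane-1,2-diamine dianion), aq. NaOCl (pH 11.3), 4-phenylpyridine N-oxide, CH2Cl2, 0 °C
Reagents that add atoms: sodium hypochlorite, [Na+].[O-]Cl
Why: Jacobsen–Katsuki epoxidation, for which cis-cinnamate esters are a well-behaved substrate class: the (S,S)-catalyst should transfer oxygen to the alkene face that gives the (2S,3S)-cis-epoxide, and the N-oxide additive limits leakage to the trans-epoxide.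

Step 3
Reactants: 4 2,3-dihydroxybenzaldehyde
Product: 5 2,3-bis(benzyloxy)benzaldehyde
Conditions: PhCH2Br, K2CO3, DMF, rt
Reagents that add atoms: benzyl bromide, BrCc1ccccc1
Why: Williamson ether synthesis on both phenols; no stereocenter is involved.

Step 4
Reactants: 5 2,3-bis(benzyloxy)benzaldehyde
Product: 7 2,3-bis(benzyloxy)phenol, via aryl formate 6 (not isolated)
Conditions: 3-ClC6H4CO3H, CH2Cl2, 0 °C to rt; then K2CO3 (cat.), MeOH
Reagents that add atoms: 3-chloroperoxybenzoic acid, O=C(OO)c1cccc(Cl)c1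
Why: Dakin-type Baeyer–Villiger oxidation: the electron-rich aryl group migrates to oxygen to give formate 6, which mild methanolysis cleaves to the phenol.

Step 5
Reactants: 3 methyl (2S,3S)-3-[4-(benzyloxy)phenyl]oxirane-2-carboxylate, 7 2,3-bis(benzyloxy)phenol
Product: 8 methyl (2S,3R)-3-[2,3-bis(benzyloxy)phenoxy]-3-[4-(benzyloxy)phenyl]-2-hydroxypropanoate
Conditions: Cs2CO3 (0.3 equiv), MeCN, 50 °C
Reagents that add atoms: none
Why: Base-catalysed SN2 opening of a 3-arylglycidate by a phenoxide at the benzylic carbon (the usual site for heteroatom nucleophiles): attack anti to the epoxide oxygen inverts that carbon and leaves the hydroxyl-bearing carbon untouched, so the cis-epoxide gives the (2S,3R) ester that maps onto the 2,3-cis relationship of the lower unit.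

Step 6
Reactants: 8 methyl (2S,3R)-3-[2,3-bis(benzyloxy)phenoxy]-3-[4-(benzyloxy)phenyl]-2-hydroxypropanoate
Product: 11 (2R,3R,4R)-7,8-bis(benzyloxy)-2-[4-(benzyloxy)phenyl]-3,4-dihydro-2H-chromene-3,4-diol (2,3-cis-3,4-cis), via aluminium acetal 9 (not isolated), via aluminoxy aldehyde 10 (not isolated)
Conditions: i-Bu2AlH (2.1 equiv), CH2Cl2, −78 °C; then Me2AlCl (3 equiv), −78 to −30 °C; aq. potassium sodium tartrate
Reagents that add atoms: none
Why: Proposed new method: i-Bu2AlH deprotonates the C3 hydroxyl and semi-reduces the ester to the chelated aluminium acetal 9; Me2AlCl then pulls off methoxide to give aldehyde 10, whose carbonyl oxygen and C3 aluminoxy oxygen sit in a five-membered chelate, and ring-A carbon C4a (ortho to O1, para to the C7 benzyloxy group) attacks the activated carbonyl carbon, the Wheland proton being consumed by an Al–C bond so that the product leaves as a cyclic aluminium diolate that cannot ionise at C4. The closest known reaction types are the intramolecular Friedel–Crafts hydroxyalkylation of arene-tethered aldehydes (Bobbitt-type closures to 4-hydroxy heterocycles), Me2AlCl-promoted carbonyl-ene and Prins closures with proton scavenging, and Lewis-acid reactions of aluminium acetals made in situ from alpha-oxygenated esters. Ring C closes in the 6-exo-trig mode, the arene carbon adding to a carbonyl whose oxygen stays outside the ring. The new C4 centre is set by the chelate within the half-chair transition state: with the 2-aryl group pseudo-equatorial the C3–O bond is axial, and the aluminium bridge holds the carbonyl oxygen gauche to O3, which is possible only for a pseudo-equatorial C4–O bond, that is the 3,4-cis (4R) alcohol, whereas an unchelated, dipole-opposed (Cornforth-type) geometry with the two oxygens anti would give the 3,4-trans epimer. The step needs regioselectivity, secured because C4a is the only ring carbon the three-atom tether can reach and C8 is substituted, and chemoselectivity against ionisation of the benzylic C2–O1 ether, secured by the mild aluminium Lewis acid at low temperature and by the electron-withdrawing, metal-bound oxygen on C3.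

Step 7
Reactants: 11 (2R,3R,4R)-7,8-bis(benzyloxy)-2-[4-(benzyloxy)phenyl]-3,4-dihydro-2H-chromene-3,4-diol
Product: 12 3,4-O-benzylidene acetal of 11 (cis-fused 2-phenyl-1,3-dioxolane, configuration at C2, C3 and C4 as in 11, either configuration at the acetal carbon)
Conditions: PhCH(OMe)2, pyridinium p-toluenesulfonate (cat.), CH2Cl2, rt
Reagents that add atoms: benzaldehyde dimethyl acetal, COC(OC)c1ccccc1
Why: Acid-catalysed transacetalisation: the cis-3,4-diol spans a five-membered benzylidene acetal that blocks O-alkylation and ionisation at C4 in the coupling and falls off in the final hydrogenolysis; the new acetal carbon is of no consequence.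

Step 8
Reactants: 13 1-(2,3,4-trihydroxyphenyl)ethanone
Product: 14 1-[3,4-bis(benzyloxy)-2-hydroxyphenyl]ethanone
Conditions: PhCH2Br (2.1 equiv), K2CO3, DMF, rt
Reagents that add atoms: benzyl bromide, BrCc1ccccc1
Why: Williamson ether synthesis: the C2 hydroxyl, hydrogen-bonded to the ketone, is the least nucleophilic of the three and should stay free with two equivalents of benzyl bromide.

Step 9
Reactants: 14 1-[3,4-bis(benzyloxy)-2-hydroxyphenyl]ethanone
Product: 16 7,8-bis(benzyloxy)-4H-chromen-4-one, via enaminone 15 (not isolated)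
Conditions: Me2NCH(OMe)2, 100 °C; then conc. HCl, CH2Cl2, 40 °C
Reagents that add atoms: N,N-dimethylformamide dimethyl acetal, COC(OC)N(C)C
Why: Enaminone route to chromones: condensation of the methyl ketone with the amide acetal gives enaminone 15, and acid-promoted conjugate addition of the phenol with loss of dimethylamine closes the pyranone ring.

Step 10
Reactants: 16 7,8-bis(benzyloxy)-4H-chromen-4-one, 17 [4-(benzyloxy)phenyl]boronic acid
Product: 18 (2S)-7,8-bis(benzyloxy)-2-[4-(benzyloxy)phenyl]-2,3-dihydro-4H-chromen-4-one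
Conditions: Pd(OCOCF3)2 (5 mol%), (R)-t-BuPyOx (6 mol%), NH4PF6 (30 mol%), H2O (5 equiv), ClCH2CH2Cl, 60 °C
Reagents that add atoms: none
Why: Palladium-catalysed asymmetric conjugate addition of an arylboronic acid to a chromone with a pyridine-oxazoline ligand: enantioface-selective insertion of the C2=C3 bond into the aryl–palladium bond sets C2, and the R ligand ((R)-4-tert-butyl-2-(pyridin-2-yl)-4,5-dihydrooxazole) is chosen because it should give the 2S flavanone.

Step 11
Reactants: 18 (2S)-7,8-bis(benzyloxy)-2-[4-(benzyloxy)phenyl]-2,3-dihydro-4H-chromen-4-one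
Product: 19 (2S)-7,8-bis(benzyloxy)-2-[4-(benzyloxy)phenyl]-3,4-dihydro-2H-chromen-4-ol (C4 epimers, mainly 2,4-cis)
Conditions: NaBH4, THF/MeOH, 0 °C
Reagents that add atoms: none
Why: Borohydride reduction of the aryl ketone; axial hydride delivery should give mainly the 2,4-cis alcohol, but the C4 configuration is lost on ionisation in step 12 and both epimers converge.

Step 12
Reactants: 19 (2S)-7,8-bis(benzyloxy)-2-[4-(benzyloxy)phenyl]-3,4-dihydro-2H-chromen-4-ol, 12 3,4-O-benzylidene acetal of 11 (2.5 equiv, the excess is recovered)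
Product: 21 3,4-O-benzylidene acetal of (2R,3R,4R)-7,8-bis(benzyloxy)-6-{(2S,4R)-7,8-bis(benzyloxy)-2-[4-(benzyloxy)phenyl]-3,4-dihydro-2H-chromen-4-yl}-2-[4-(benzyloxy)phenyl]-3,4-dihydro-2H-chromene-3,4-diol (upper unit 2,4-trans; its C4 is 4R here and 4S in 22 only because the benzyl ethers change the CIP ranking), via benzylic cation 20 (not isolated)
Conditions: BF3·OEt2 (0.3 equiv), 4 Å molecular sieves, CH2Cl2, −40 to −20 °C
Reagents that add atoms: none
Why: Friedel–Crafts alkylation by a flavan-4-yl cation, the standard interflavan coupling: BF3 ionises the C4 hydroxyl (lost as water, taken up by the sieves) to the para-oxygen-stabilised cation 20, which is attacked by C6 of 12 (ortho to the C7 oxygen and para to O1, the only strongly activated free position) along a pseudo-axial trajectory on the face anti to the pseudo-equatorial 2-aryl group, which should set the upper C4 centre 2,4-trans.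

Step 13
Reactants: 21 hexabenzyl benzylidene-protected dimer
Product: 22 (2R,3R,4R)-6-[(2S,4S)-7,8-dihydroxy-2-(4-hydroxyphenyl)-3,4-dihydro-2H-chromen-4-yl]-2-(4-hydroxyphenyl)-3,4-dihydro-2H-chromene-3,4,7,8-tetrol (CNP0209379.1)
Conditions: H2 (1 atm), Pd(OH)2/C, EtOAc/MeOH, rt, work-up under argon
Reagents that add atoms: none
Why: Catalytic hydrogenolysis under neutral conditions should cleave the six aryl benzyl ethers and the benzylidene acetal without touching any stereocenter.

**Compound list**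
1 | 4-(benzyloxy)benzaldehyde | O=Cc1ccc(OCc2ccccc2)cc1 | starting material
2 | methyl (2Z)-3-[4-(benzyloxy)phenyl]prop-2-enoate | COC(=O)/C=C\c1ccc(OCc2ccccc2)cc1 | intermediate
3 | methyl (2S,3S)-3-[4-(benzyloxy)phenyl]oxirane-2-carboxylate (cis) | O1[C@@H](c2ccc(OCc3ccccc3)cc2)[C@H]1C(=O)OC | intermediate
4 | 2,3-dihydroxybenzaldehyde | O=Cc1cccc(O)c1O | starting material
5 | 2,3-bis(benzyloxy)benzaldehyde | O=Cc1cccc(OCc2ccccc2)c1OCc1ccccc1 | intermediate
6 | 2,3-bis(benzyloxy)phenyl formate | O=COc1cccc(OCc2ccccc2)c1OCc1ccccc1 | intermediate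
7 | 2,3-bis(benzyloxy)phenol | Oc1cccc(OCc2ccccc2)c1OCc1ccccc1 | intermediate
8 | methyl (2S,3R)-3-[2,3-bis(benzyloxy)phenoxy]-3-[4-(benzyloxy)phenyl]-2-hydroxypropanoate | c1ccccc1COc1cccc(O[C@H](c2ccc(OCc3ccccc3)cc2)[C@H](O)C(=O)OC)c1OCc1ccccc1 | intermediate
9 | bis(diisobutylaluminium) derivative of the methyl hemiacetal of the aldehyde from 8 (both oxygens aluminated, either configuration at the acetal carbon) | c1ccccc1COc1cccc(O[C@H](c2ccc(OCc3ccccc3)cc2)[C@H](O[Al](CC(C)C)CC(C)C)C(OC)O[Al](CC(C)C)CC(C)C)c1OCc1ccccc1 | intermediate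
10 | (2S,3R)-3-[2,3-bis(benzyloxy)phenoxy]-3-[4-(benzyloxy)phenyl]-2-hydroxypropanal as its O-diisobutylaluminium alkoxide | c1ccccc1COc1cccc(O[C@H](c2ccc(OCc3ccccc3)cc2)[C@H](O[Al](CC(C)C)CC(C)C)C=O)c1OCc1ccccc1 | intermediate
11 | (2R,3R,4R)-7,8-bis(benzyloxy)-2-[4-(benzyloxy)phenyl]-3,4-dihydro-2H-chromene-3,4-diol | c1ccccc1COc1ccc2c(c1OCc1ccccc1)O[C@H](c1ccc(OCc3ccccc3)cc1)[C@H](O)[C@@H]2O | intermediate
12 | 3,4-O-benzylidene acetal of 11 | c1ccccc1COc1ccc2c(c1OCc1ccccc1)O[C@H](c1ccc(OCc3ccccc3)cc1)[C@H](OC(c1ccccc1)O3)[C@@H]23 | intermediate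
13 | 1-(2,3,4-trihydroxyphenyl)ethanone | CC(=O)c1ccc(O)c(O)c1O | starting material
14 | 1-[3,4-bis(benzyloxy)-2-hydroxyphenyl]ethanone | CC(=O)c1ccc(OCc2ccccc2)c(OCc2ccccc2)c1O | intermediate
15 | (2E)-1-[3,4-bis(benzyloxy)-2-hydroxyphenyl]-3-(dimethylamino)prop-2-en-1-one | CN(C)/C=C/C(=O)c1ccc(OCc2ccccc2)c(OCc2ccccc2)c1O | intermediate
16 | 7,8-bis(benzyloxy)-4H-chromen-4-one | O=c1ccoc2c1ccc(OCc1ccccc1)c2OCc1ccccc1 | intermediate
17 | [4-(benzyloxy)phenyl]boronic acid | OB(O)c1ccc(OCc2ccccc2)cc1 | starting material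
18 | (2S)-7,8-bis(benzyloxy)-2-[4-(benzyloxy)phenyl]-2,3-dihydro-4H-chromen-4-one | c1ccccc1COc1ccc(cc1)[C@@H]1CC(=O)c2ccc(OCc3ccccc3)c(OCc3ccccc3)c2O1 | intermediate
19 | (2S)-7,8-bis(benzyloxy)-2-[4-(benzyloxy)phenyl]-3,4-dihydro-2H-chromen-4-ol (C4 epimers) | c1ccccc1COc1ccc(cc1)[C@@H]1CC(O)c2ccc(OCc3ccccc3)c(OCc3ccccc3)c2O1 | intermediate
20 | (2S)-7,8-bis(benzyloxy)-2-[4-(benzyloxy)phenyl]-3,4-dihydro-2H-chromen-4-ylium hydroxytrifluoroborate | c1ccccc1COc1ccc(cc1)[C@@H]1C[CH+]c2ccc(OCc3ccccc3)c(OCc3ccccc3)c2O1.O[B-](F)(F)F | intermediate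
21 | 3,4-O-benzylidene acetal of the hexabenzyl (4→6) dimer (lower unit as in 12, upper unit (2S)-2,4-trans) | c1ccccc1COc1ccc([C@@H]2C[C@@H](c3cc4c(c(OCc5ccccc5)c3OCc5ccccc5)O[C@H](c3ccc(OCc5ccccc5)cc3)[C@H](OC(c5ccccc5)O6)[C@@H]46)c3ccc(OCc5ccccc5)c(OCc5ccccc5)c3O2)cc1 | intermediate
22 | (2R,3R,4R)-6-[(2S,4S)-7,8-dihydroxy-2-(4-hydroxyphenyl)-3,4-dihydro-2H-chromen-4-yl]-2-(4-hydroxyphenyl)-3,4-dihydro-2H-chromene-3,4,7,8-tetrol | Oc1ccc([C@@H]2C[C@@H](c3cc4c(c(O)c3O)O[C@H](c3ccc(O)cc3)[C@H](O)[C@@H]4O)c3ccc(O)c(O)c3O2)cc1 | target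

**Step count and risks**
Total steps: 13. Longest linear sequence: 7 steps (3, 4, 5, 6, 7, 12, 13; equally 1, 2, 5, 6, 7, 12, 13).

Steps most likely to fail:

Step 6 (Proposed new method). The telescoped sequence may fail in three ways. Ring closure may be outrun by methyl or hydride transfer to the aldehyde. The benzylic C2–O1 ether may ionise under the Lewis acid. Chelation may be lost, so that the 3,4-trans epimer forms. The fallback uses known chemistry, separates the events and takes the C4 configuration from a hydride reduction instead of a chelate; it sets out from 8. Silylation (t-BuMe2SiOTf, 2,6-lutidine, CH2Cl2) gives methyl (2S,3R)-3-[2,3-bis(benzyloxy)phenoxy]-3-[4-(benzyloxy)phenyl]-2-[(tert-butyldimethylsilyl)oxy]propanoate F1. Reduction with i-Bu2AlH (1.1 equiv, toluene, −78 °C) gives the isolable aldehyde (2S,3R)-3-[2,3-bis(benzyloxy)phenoxy]-3-[4-(benzyloxy)phenyl]-2-[(tert-butyldimethylsilyl)oxy]propanal F2. A separate Lewis-acid-mediated intramolecular Friedel–Crafts hydroxyalkylation of this aldehyde (Me2AlCl, CH2Cl2, −78 °C) should give (2R,3R)-7,8-bis(benzyloxy)-2-[4-(benzyloxy)phenyl]-3-[(tert-butyldimethylsilyl)oxy]-3,4-dihydro-2H-chromen-4-ol F3, which is accepted as a mixture of C4 epimers. MnO2 (CH2Cl2, rt) oxidises the benzylic alcohol to (2R,3S)-7,8-bis(benzyloxy)-2-[4-(benzyloxy)phenyl]-3-[(tert-butyldimethylsilyl)oxy]-2,3-dihydro-4H-chromen-4-one F4. NaBH4 (THF/MeOH, −20 °C) should then deliver hydride anti to the axial C3 silyloxy group (Felkin–Anh control) to give the 3,4-cis alcohol (2R,3R,4R)-7,8-bis(benzyloxy)-2-[4-(benzyloxy)phenyl]-3-[(tert-butyldimethylsilyl)oxy]-3,4-dihydro-2H-chromen-4-ol F5. Bu4NF buffered with AcOH removes the silyl group (a silyl shift between O3 and O4 would be harmless), and the route is rejoined at 11.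

Step 12. The oxophilic Lewis acid may open the benzylidene acetal or ionise the lower C4–O bond, the cation may alkylate its own ring A, and facial selectivity at the upper C4 may be incomplete. The fallback sets out from 19 and changes the leaving group and the mode of activation. Thiolysis (PhCH2SH, ZnI2, CH2Cl2, 0 °C) gives (2S)-4-(benzylsulfanyl)-7,8-bis(benzyloxy)-2-[4-(benzyloxy)phenyl]-3,4-dihydro-2H-chromene F6. Its C–S bond is then activated with the thiophilic salt AgBF4 (THF, 0 °C) in the presence of 12. This soft activation should leave all C–O bonds alone, and the route is rejoined at 21.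

Step 13. Once the acetal is cleaved, hydrogenolysis may go on to break the benzylic C4–O bond of the lower unit, and the free polyphenol may oxidise in air. The fallback sets out from 21 and carries C4 through the hydrogenolysis as a ketone. Aqueous AcOH/THF removes the benzylidene group to give the hexabenzyl diol (2R,3R,4R)-7,8-bis(benzyloxy)-6-{(2S,4R)-7,8-bis(benzyloxy)-2-[4-(benzyloxy)phenyl]-3,4-dihydro-2H-chromen-4-yl}-2-[4-(benzyloxy)phenyl]-3,4-dihydro-2H-chromene-3,4-diol F7; any epimerisation at C4 here is harmless because C4 becomes a ketone next. MnO2 (CH2Cl2) should oxidise only the benzylic C4 alcohol, giving the 2,3-cis 3-hydroxy-4-ketone (2R,3S)-7,8-bis(benzyloxy)-6-{(2S,4R)-7,8-bis(benzyloxy)-2-[4-(benzyloxy)phenyl]-3,4-dihydro-2H-chromen-4-yl}-2-[4-(benzyloxy)phenyl]-3-hydroxy-2,3-dihydro-4H-chromen-4-one F8. Hydrogenolysis (H2, Pd(OH)2/C) gives the free phenolic 4-ketone (2R,3S)-6-[(2S,4S)-7,8-dihydroxy-2-(4-hydroxyphenyl)-3,4-dihydro-2H-chromen-4-yl]-3,7,8-trihydroxy-2-(4-hydroxyphenyl)-2,3-dihydro-4H-chromen-4-one F9. NaBH4 (MeOH, 0 °C) then reduces the ketone, with hydride delivery anti to the axial C3 hydroxyl expected to give the 3,4-cis alcohol; this is the classical way to free phenolic flavan-3,4-diols, and the route is rejoined at 22.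

**Further compounds**
F1 | step 6 | methyl (2S,3R)-3-[2,3-bis(benzyloxy)phenoxy]-3-[4-(benzyloxy)phenyl]-2-[(tert-butyldimethylsilyl)oxy]propanoate | c1ccccc1COc1cccc(O[C@H](c2ccc(OCc3ccccc3)cc2)[C@H](O[Si](C)(C)C(C)(C)C)C(=O)OC)c1OCc1ccccc1
F2 | step 6 | (2S,3R)-3-[2,3-bis(benzyloxy)phenoxy]-3-[4-(benzyloxy)phenyl]-2-[(tert-butyldimethylsilyl)oxy]propanal | c1ccccc1COc1cccc(O[C@H](c2ccc(OCc3ccccc3)cc2)[C@H](O[Si](C)(C)C(C)(C)C)C=O)c1OCc1ccccc1
F3 | step 6 | (2R,3R)-7,8-bis(benzyloxy)-2-[4-(benzyloxy)phenyl]-3-[(tert-butyldimethylsilyl)oxy]-3,4-dihydro-2H-chromen-4-ol (C4 epimers) | c1ccccc1COc1ccc2c(c1OCc1ccccc1)O[C@H](c1ccc(OCc3ccccc3)cc1)[C@H](O[Si](C)(C)C(C)(C)C)C2O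
F4 | step 6 | (2R,3S)-7,8-bis(benzyloxy)-2-[4-(benzyloxy)phenyl]-3-[(tert-butyldimethylsilyl)oxy]-2,3-dihydro-4H-chromen-4-one (2,3-cis) | c1ccccc1COc1ccc2c(c1OCc1ccccc1)O[C@H](c1ccc(OCc3ccccc3)cc1)[C@H](O[Si](C)(C)C(C)(C)C)C2=O
F5 | step 6 | (2R,3R,4R)-7,8-bis(benzyloxy)-2-[4-(benzyloxy)phenyl]-3-[(tert-butyldimethylsilyl)oxy]-3,4-dihydro-2H-chromen-4-ol | c1ccccc1COc1ccc2c(c1OCc1ccccc1)O[C@H](c1ccc(OCc3ccccc3)cc1)[C@H](O[Si](C)(C)C(C)(C)C)[C@@H]2O
F6 | step 12 | (2S)-4-(benzylsulfanyl)-7,8-bis(benzyloxy)-2-[4-(benzyloxy)phenyl]-3,4-dihydro-2H-chromene (C4 epimers) | c1ccccc1COc1ccc(cc1)[C@@H]1CC(SCc4ccccc4)c2ccc(OCc3ccccc3)c(OCc3ccccc3)c2O1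
F7 | step 13 | (2R,3R,4R)-7,8-bis(benzyloxy)-6-{(2S,4R)-7,8-bis(benzyloxy)-2-[4-(benzyloxy)phenyl]-3,4-dihydro-2H-chromen-4-yl}-2-[4-(benzyloxy)phenyl]-3,4-dihydro-2H-chromene-3,4-diol | c1ccccc1COc1ccc([C@@H]2C[C@@H](c3cc4c(c(OCc5ccccc5)c3OCc5ccccc5)O[C@H](c3ccc(OCc5ccccc5)cc3)[C@H](O)[C@@H]4O)c3ccc(OCc5ccccc5)c(OCc5ccccc5)c3O2)cc1
F8 | step 13 | (2R,3S)-7,8-bis(benzyloxy)-6-{(2S,4R)-7,8-bis(benzyloxy)-2-[4-(benzyloxy)phenyl]-3,4-dihydro-2H-chromen-4-yl}-2-[4-(benzyloxy)phenyl]-3-hydroxy-2,3-dihydro-4H-chromen-4-one (2,3-cis) | c1ccccc1COc1ccc([C@@H]2C[C@@H](c3cc4c(c(OCc5ccccc5)c3OCc5ccccc5)O[C@H](c3ccc(OCc5ccccc5)cc3)[C@H](O)C4=O)c3ccc(OCc5ccccc5)c(OCc5ccccc5)c3O2)cc1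
F9 | step 13 | (2R,3S)-6-[(2S,4S)-7,8-dihydroxy-2-(4-hydroxyphenyl)-3,4-dihydro-2H-chromen-4-yl]-3,7,8-trihydroxy-2-(4-hydroxyphenyl)-2,3-dihydro-4H-chromen-4-one (2,3-cis) | Oc1ccc([C@@H]2C[C@@H](c3cc4c(c(O)c3O)O[C@H](c3ccc(O)cc3)[C@H](O)C4=O)c3ccc(O)c(O)c3O2)cc1
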